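(All constants are made up; the flask was simulated.)

Count this flask in millimolar of the final volume, and ask where each acid set free goes once it has left the electrophile.

solid electrophile 0.020 M; nucleophile 1.80 equiv (fed, over 4.0 h); free base 3.00 equiv; time 40 h; the fed solution adds 0.50 times the starting volume

    acid set free + free base ⇌ salt of the base (K1 = 18 /M, k1 = 510 /M/h)
    nucleophile + acid set free ⇌ protonated nucleophile, settled at all times (K2 = 570 /M)
    electrophile + nucleophile → acid set free + target (k3 = 8.9 /M/h)
    solid electrophile ⇌ electrophile, rate k4*(cs4 - [electrophile]) while solid is left; crystals form when [electrophile] > cs4 (cs4 = 4.0 mM, k4 = 3.0 /h)
    electrophile + target → side product (k5 = 1.8 /M/h)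

- a species is counted by the solid electrophile in it: one side product counts as two
- charges are per starting volume, the dose included; the dosed solution carries all of it
- given per volume of solution although it is solid: solid electrophile
- at the start none of the solid electrophile is in solution
- what has only dissolved of solid electrophile counts as not reacted
- run time (flask): 40 h

1. part of the solid electrophile that has reacted (what has only dissolved counts as not reacted) at 40 h
2. share of the unused nucleophile that is free and not bound as protonated nucleophile, at 40 h

Per final volume, this flask holds 13.3 mM of electrophile (solid at first), 24.0 mM of nucleophile and 40.0 mM of free base.

The first chemist counts charges: the free base is more than the acid the electrophile can give, so the free base should hold the acid and the free share of the nucleophile should stand near 100 %.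

The second chemist, whose reckoning I take as mine, compares constants: one nucleophile binds acid 31.7 times as strongly as one free base. When free and protonated nucleophile stand level, c(acid set free) is 1.75 mM, and that acid together with what the free base, taken at its charge, holds comes to 3.02 mM. This amount, the acid kept off the nucleophile at that level point, is the acid room. It is less than the charge of free base.

An electrophile molecule has a fork too: nucleophile gives acid, target gives side product and no acid. With c(nucleophile) level with c(target), a rough middle for the run, the selectivity factor gives the acid way a chance of 83.2%. Taking the whole charge as used, the acid made is 11.1 mM, and 12.9 mM of nucleophile stays unused.

With f the free share, the balance reads: acid made = (1 − f)(unused nucleophile + room/f). Solved, it gives 5.67 mM free, so 43.9%. Holding the end pace of electrophile loss over the run, as if the whole charge stood dissolved from the start, gives a crude 94.0%.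

The forecast, 94% and 44%, stands on the second side: “Acid partitions mainly onto the nucleophile”.

This flask gives 93.6% and 43.0%.

The first view's free share comes near this flask at 4.00 h, with 94.4% free, while the target stands below the room; but even then the salt of the base, at 7.45 × 10⁻⁵ M, holds less acid than the protonated nucleophile, at 0.00127 M. The neighbour flask with 0.450 equiv of nucleophile has made 3.67 mM of acid, counted as target plus half the side product; the room gives 53.8% free, and that flask shows 53.5%. This flask is not at rest at 40.0 h: by 400 h, electrophile falls from 6.43% to 0% and side product rises from 18.8% to 22.5%. Acid made reaches 11.8 mM, and the room puts the free share at 40.2%.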